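## Structural features

- The target 17 is a 2,3,5-trisubstituted oxane (ring atoms O1, C2, C3, C4, C5, C6). C2 carries a 4-hydroxyphenyl ring, C3 an (E)-3-(4-hydroxyphenyl)prop-2-enyl chain, and C5 an exocyclic carbinol carbon C1' (OH plus a third 4-hydroxyphenyl ring). C4 and C6 are CH2.
- There are four stereocentres. C2 (R) and C3 (S) are adjacent, C5 (R) is 1,3 to C3 across C4, and C1' (R) is adjacent to C5. The alkene is E.
- All three ring substituents are cis. In the chair with the C3 and C5 groups equatorial the C2 aryl group is axial, so the target is the less stable C2 epimer. C2 must be set kinetically and never equilibrated.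
- The C2–O1 and C1'–OH bonds are 4-hydroxybenzylic. Acids or Lewis acids ionise them to benzylic cations or quinone methides, which would epimerise C2, and hydrogenolysis cleaves them. The styrene and three free phenols add to the sensitivity.
- The structure hides a symmetry. C4 is flanked by C3 and C5, and each of these bears an ArCH(O) carbon (C2 or C1') and a one-carbon arm (the cinnamyl CH2 or C6). With both arms written as CH2OH, the C2/C3/C5/C1' array is (R,R,R,R) and C2-symmetric about C4.
- The real difficulty is to set four stereocentres, including the contra-thermodynamic C2, in one relative and absolute sense without acid. The key step exploits the twofold axis through C4: it sets C2, C3, C5 and C1' in one operation on a bis(β-keto ester) whose central carbon C4 comes from formaldehyde.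
- In one sentence, the route is a ketoreductase-catalysed double dynamic kinetic resolution of the stereorandom methylene-bridged bis(β-keto ester) 4.

## Logic of the disconnections

**17 to 16.** Four O–Si bonds are cut (three phenolic, one at C1'). Silyl ethers are chosen because fluoride removes them without acid, base or hydrogen. The forward step must keep the phenoxides buffered so that the 4-hydroxybenzylic C–O bonds at C2 and C1' stay intact.

**16 to 12 and 14.** The single bond between the CH2 on C3 and the styrenyl CH is cut. This puts the arm on C3 at the same length and oxidation level as C6, which exposes the hidden symmetry, and the E alkene arrives preformed in 14. The forward step is an sp3–sp2 coupling that must avoid β-hydride elimination and keep the alkene geometry. 14 is traced to 13 by cutting the C=C bond, a one-carbon E-selective homologation of an aldehyde.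

**12 to 11, 10 and 9.** The O1–C6 bond is cut, not O1–C2. C2 keeps its oxygen, so its configuration is fixed in the acyclic precursor and never touched during ring closure. The ring and its three stereocentres reduce to an acyclic chain with two CH2O arms. The forward closure must use only the C2 oxygen, so the C1' oxygen has to be masked, and the 6-exo closure onto C6 must beat the 4-exo closure onto the arm at C3.

**9 to 8 and 7.** The two primary alcohols are traced to ester groups, and one O–Si bond at C1' is cut. 7 is C2-symmetric, so its two carbinol hydroxyls are homotopic and mono-silylation can give only one product. That silyl group decides which carbinol becomes the ring oxygen and which stays exocyclic. The forward step must be controlled against double silylation.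

**7 to 6 and 4 (key).** Two phenolic O–Si bonds are cut, then the C–H bonds at C2 and C1' (hydride). The C–H bonds at C3 and C5 are set in the same operation through epimerisation. All four stereocentres vanish: 4 is a stereorandom mixture made from achiral materials. The forward step must reduce both aryl ketones from the same face and select the same α-epimer in each half, with the α-centres equilibrating faster than the slower epimer reacts.

**4 to 2 and formaldehyde.** The C3–C4 and C4–C5 bonds are cut. C4 is a methylene between two carbons that are each α to two carbonyl groups, so it is a formaldehyde-level carbon bridging two identical nucleophiles. The molecule is halved. The forward step needs a 2:1 stoichiometry and must stop at the bis-adduct.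

**2 to 1.** The bond between the ketone α-carbon and the ester carbonyl is cut. The forward step is a Claisen-type ethoxycarbonylation of a methyl ketone.

## Other disconnections considered

**Alternative 1:** (the first that comes to mind) Cut C2–aryl and C2–H.
- Forward key step: an aryl-metal nucleophile adds to δ-lactone A1 to give lactol A2, and the derived oxocarbenium ion is reduced with Et3SiH and BF3·OEt2.
- Hydride should add axially to the half-chair that keeps the C3 and C5 groups pseudo-equatorial. That places the C2 aryl equatorial, trans to the C3 chain, the opposite of what the target needs.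
- The Lewis acid should also ionise the silyloxybenzylic C1'–O bond and, after reduction, the new C2–O1 bond, which drives C2 further toward the stable epimer.
- A1 needs C3, C5 and C1' set in separate auxiliary-controlled steps, so the route is longer and ends on the wrong side of the C2 problem.

**Alternative 2:** (biomimetic) Cut O1–C2 as a conjugate addition.
- Forward key step: the C6 hydroxyl of quinone methide A3 adds to the exocyclic carbon, closing the oxane.
- The addition is reversible under the conditions that generate the quinone methide, so C2 should settle in the all-equatorial arrangement, again the wrong epimer.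
- The 4-hydroxybenzylic alcohol at C1' can enter the same quinone methide manifold and lose its configuration.
- C3, C5 and C1' must still be made beforehand, so the step solves only the ring, and with the wrong selectivity.

**Alternative 3:** Cut C3–C4 along the natural 1,5-dicarbonyl polarity.
- Forward key step: the enolate of ketone A5 adds to the Baylis–Hillman-derived acrylate A4, followed by α-protonation.
- C3 is set by acyclic enolate face selectivity and C5 by protonation next to an existing stereocentre; both are weakly controlled. C2 then needs a separate ketone reduction.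
- That makes three stereo-determining events against one catalyst-controlled operation in the chosen plan.
- The chosen plan uses the same polarity insight (C4 as a formaldehyde carbon between two enolisable carbons) but applies it symmetrically, so one reagent sets all four centres.

Key step: step 3

Remark: a ketoreductase with anti and Si-face selectivity on 4 is assumed to be identifiable by screening a commercial enzyme panel; all configurations below are written for such an enzyme.

Abbreviations: TIPS = triisopropylsilyl, TBS = tert-butyldimethylsilyl, Ts = 4-methylbenzenesulfonyl. Target locants (O1, C2–C6, C1') are used for all intermediates.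

## Steps

Step 1
Reactants: 1 1-(4-hydroxyphenyl)ethan-1-one
Product: 2 ethyl 3-(4-hydroxyphenyl)-3-oxopropanoate
Conditions: NaH (3 equiv), (EtO)2CO, THF, reflux; then aq. HCl
Reagents that add atoms: diethyl carbonate, CCOC(=O)OCC
Why: Claisen-type ethoxycarbonylation of the methyl ketone enolate; excess hydride covers the phenol and the acidic product, whose deprotonation drives the condensation.

Step 2
Reactants: 2 ethyl 3-(4-hydroxyphenyl)-3-oxopropanoate (2 equiv)
Product: 4 diethyl 2,4-bis(4-hydroxybenzoyl)pentanedioate (interconverting racemic and meso forms), via ethyl 2-(4-hydroxybenzoyl)prop-2-enoate 3 (not isolated)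
Conditions: (CH2O)n (0.5 equiv as CH2O), piperidine (10 mol %), EtOH, 0 °C to rt
Reagents that add atoms: formaldehyde (as paraformaldehyde), C=O
Why: Knoevenagel condensation gives the methylene compound 3, which is trapped at once by a second enolate of 2 in a Michael addition; the aryl ketones have no α'-hydrogens, so the 1,5-diketone cannot close by aldol, and the labile stereocentres need no control.

Step 3
Reactants: 4 diethyl 2,4-bis(4-hydroxybenzoyl)pentanedioate
Product: 6 diethyl (2S,4S)-2,4-bis[(R)-hydroxy(4-hydroxyphenyl)methyl]pentanedioate, via mono-reduced hydroxy keto diester 5 (not isolated)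
Conditions: ketoreductase (anti- and Si-face-selective, from panel screening), NADP+ (cat.), i-PrOH (15% v/v), KH2PO4/K2HPO4 buffer (0.1 M, pH 7.5), MgSO4 (2 mM), DMSO (10% v/v), 30 °C
Reagents that add atoms: none
Why: NADPH in the ketoreductase transfers hydride to the Si face of an aryl ketone of 4 while an active-site tyrosine protonates the oxygen, and only the α-epimer whose ester and chain fit the pocket is turned over; the α-carbons of the unreduced β-keto ester epimerise through the enol at pH 7.5 faster than the disfavoured epimer is reduced, so each half passes through one diastereomeric transition state (dynamic kinetic resolution). The closest known reaction type is the ketoreductase-catalysed dynamic kinetic resolution of α-alkyl β-aryl β-keto esters, here run twice on one molecule through intermediate 5. No ring is closed in this step. C2 and C1' (both R) are set by the enzyme's facial selectivity at the carbonyl; C3 and C5 are set by its choice between the equilibrating α-epimers, which fixes the anti relationship in each half. The step needs anti over syn and the same absolute sense in both halves; the C4 methylene spacer makes the halves independent α-alkyl β-keto esters, so catalyst control should override any influence of the half already reduced. Because the two events are identical, an occasional wrong-sense reduction ends in a separable diastereomer and not in the enantiomer, which should lift the enantiomeric purity of 6 above that of a single reduction. The phenols are left free to keep the substrate small and hydrophilic at the para positions; isopropanol regenerates NADPH and leaves as acetone.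

Step 4
Reactants: 6 diethyl (2S,4S)-2,4-bis[(R)-hydroxy(4-hydroxyphenyl)methyl]pentanedioate
Product: 7 diethyl (2S,4S)-2,4-bis[(R)-hydroxy(4-TIPSO-phenyl)methyl]pentanedioate
Conditions: TIPSCl (2.2 equiv), imidazole, DMF, 0 °C to rt
Reagents that add atoms: triisopropylsilyl chloride, CC(C)[Si](Cl)(C(C)C)C(C)C
Why: Chemoselective O-silylation; the bulky chlorosilane reacts with the acidic, unhindered phenols and should leave the hindered secondary benzylic alcohols untouched. The aryl TIPS ethers are robust toward the hydride and alkoxide conditions that follow.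

Step 5
Reactants: 7 diethyl (2S,4S)-2,4-bis[(R)-hydroxy(4-TIPSO-phenyl)methyl]pentanedioate
Product: 8 diethyl (2S,4S)-2-[(R)-(TBSO)(4-TIPSO-phenyl)methyl]-4-[(R)-hydroxy(4-TIPSO-phenyl)methyl]pentanedioate
Conditions: TBSOTf (0.9 equiv), 2,6-lutidine, CH2Cl2, −78 °C; recovered 7 recycled
Reagents that add atoms: tert-butyldimethylsilyl trifluoromethanesulfonate, CC(C)(C)[Si](C)(C)OS(=O)(=O)C(F)(F)F
Why: Terminus differentiation of a C2-symmetric diol: the two carbinols are homotopic, so silylation of either gives the same compound 8. Sub-stoichiometric silyl triflate at low temperature limits double silylation, and the silylated carbinol becomes the exocyclic C1'.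

Step 6
Reactants: 8 diethyl (2S,4S)-2-[(R)-(TBSO)(4-TIPSO-phenyl)methyl]-4-[(R)-hydroxy(4-TIPSO-phenyl)methyl]pentanedioate
Product: 9 (2R,4R)-2-[(R)-(TBSO)(4-TIPSO-phenyl)methyl]-4-[(R)-hydroxy(4-TIPSO-phenyl)methyl]pentane-1,5-diol
Conditions: LiBH4, THF, MeOH (cat.), 0 °C to rt
Reagents that add atoms: none
Why: Borohydride reduction of both esters to primary alcohols; no stereocentre is touched (the descriptors at C3 and C5 change only through CIP priorities), and the mild hydride should spare the silyl ethers.

Step 7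
Reactants: 9 (2R,4R)-2-[(R)-(TBSO)(4-TIPSO-phenyl)methyl]-4-[(R)-hydroxy(4-TIPSO-phenyl)methyl]pentane-1,5-diol
Product: 11 [(2R,3R,5R)-5-[(R)-(TBSO)(4-TIPSO-phenyl)methyl]-2-(4-TIPSO-phenyl)oxan-3-yl]methyl 4-methylbenzenesulfonate, via bis-tosylate 10 (not isolated)
Conditions: TsCl (2.2 equiv), Et3N, Me3N·HCl (cat.), CH2Cl2, 0 °C; aqueous wash; then NaH (1.5 equiv), THF, 0 °C to rt
Reagents that add atoms: 4-methylbenzenesulfonyl chloride, Cc1ccc(cc1)S(Cl)(=O)=O
Why: Amine-catalysed tosylation is selective for the two primary alcohols over the hindered benzylic one; the C2 alkoxide then closes the oxane by 6-exo-tet Williamson displacement at C6, the only alternative being a slow 4-exo closure. C2 keeps its configuration because its C–O bond is not broken, and the silylated C1' oxygen cannot form a second ether bridge to the arm on C3.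

Step 8
Reactants: 11 [(2R,3R,5R)-5-[(R)-(TBSO)(4-TIPSO-phenyl)methyl]-2-(4-TIPSO-phenyl)oxan-3-yl]methyl 4-methylbenzenesulfonate
Product: 12 (2R,3S,5R)-5-[(R)-(TBSO)(4-TIPSO-phenyl)methyl]-3-(iodomethyl)-2-(4-TIPSO-phenyl)oxane
Conditions: NaI (5 equiv), acetone, reflux
Reagents that add atoms: sodium iodide, [Na+].[I-]
Why: Finkelstein displacement of the primary tosylate; precipitation of sodium tosylate drives it, and no stereocentre is involved (the C3 descriptor changes by CIP priority only).

Step 9
Reactants: 13 4-[(tert-butyldimethylsilyl)oxy]benzaldehyde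
Product: 14 tert-butyl{4-[(E)-2-iodoethenyl]phenoxy}dimethylsilane
Conditions: CrCl2 (6 equiv), CHI3 (2 equiv), THF, 0 °C to rt
Reagents that add atoms: iodoform, IC(I)I
Why: Takai olefination; the geminal dichromium species from iodoform adds to the aldehyde and eliminates anti, which should give the E alkenyl iodide with high selectivity for an aromatic aldehyde.

Step 10
Reactants: 12 (2R,3S,5R)-5-[(R)-(TBSO)(4-TIPSO-phenyl)methyl]-3-(iodomethyl)-2-(4-TIPSO-phenyl)oxane; 14 tert-butyl{4-[(E)-2-iodoethenyl]phenoxy}dimethylsilane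
Product: 16 (2R,3S,5R)-5-[(R)-(TBSO)(4-TIPSO-phenyl)methyl]-3-[(E)-3-(4-TBSO-phenyl)prop-2-enyl]-2-(4-TIPSO-phenyl)oxane, via alkylzinc iodide 15 (not isolated)
Conditions: Zn dust (activated with TMSCl and BrCH2CH2Br), LiCl, THF, 40 °C; then 14, Pd(OAc)2 (3 mol %), SPhos (6 mol %), THF, rt
Reagents that add atoms: none
Why: LiCl-promoted zinc insertion into the primary iodide, then Negishi sp3–sp2 cross-coupling; oxidative addition of 14 to zerovalent palladium and reductive elimination retain the E geometry, and the bulky biaryl phosphine should make reductive elimination faster than β-hydride elimination. The organozinc has no β-leaving group and tolerates the silyl ethers.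

Step 11
Reactants: 16 (2R,3S,5R)-5-[(R)-(TBSO)(4-TIPSO-phenyl)methyl]-3-[(E)-3-(4-TBSO-phenyl)prop-2-enyl]-2-(4-TIPSO-phenyl)oxane
Product: 17 4-[(E)-3-[(2R,3S,5R)-5-[(R)-hydroxy(4-hydroxyphenyl)methyl]-2-(4-hydroxyphenyl)oxan-3-yl]prop-1-enyl]phenol (target, CNP0182155.1)
Conditions: TBAF (6 equiv), AcOH (6 equiv), THF, 0 °C to rt
Reagents that add atoms: none
Why: Fluoride-mediated cleavage of the two aryl TIPS ethers, the aryl TBS ether and the secondary TBS ether; acetic acid keeps the phenols protonated, so the 4-hydroxybenzylic C2–O1 and C1'–O bonds should not be pushed toward quinone methides and C2 stays kinetically fixed.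

## Compound list

1 | 1-(4-hydroxyphenyl)ethan-1-one | CC(=O)c1ccc(O)cc1 | starting material
2 | ethyl 3-(4-hydroxyphenyl)-3-oxopropanoate | CCOC(=O)CC(=O)c1ccc(O)cc1 | intermediate
3 | ethyl 2-(4-hydroxybenzoyl)prop-2-enoate | CCOC(=O)C(=C)C(=O)c1ccc(O)cc1 | intermediate (not isolated)
4 | diethyl 2,4-bis(4-hydroxybenzoyl)pentanedioate (stereoisomer mixture) | CCOC(=O)C(CC(C(=O)OCC)C(=O)c1ccc(O)cc1)C(=O)c1ccc(O)cc1 | intermediate
5 | diethyl (2S)-2-[(R)-hydroxy(4-hydroxyphenyl)methyl]-4-(4-hydroxybenzoyl)pentanedioate (C4 epimerising) | CCOC(=O)[C@H]([C@@H](O)c1ccc(O)cc1)CC(C(=O)OCC)C(=O)c1ccc(O)cc1 | intermediate (not isolated)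
6 | diethyl (2S,4S)-2,4-bis[(R)-hydroxy(4-hydroxyphenyl)methyl]pentanedioate | CCOC(=O)[C@H]([C@@H](O)c1ccc(O)cc1)C[C@@H]([C@@H](O)c1ccc(O)cc1)C(=O)OCC | intermediate
7 | diethyl (2S,4S)-2,4-bis[(R)-hydroxy{4-[(triisopropylsilyl)oxy]phenyl}methyl]pentanedioate | CCOC(=O)[C@H]([C@@H](O)c1ccc(O[Si](C(C)C)(C(C)C)C(C)C)cc1)C[C@@H]([C@@H](O)c1ccc(O[Si](C(C)C)(C(C)C)C(C)C)cc1)C(=O)OCC | intermediate
8 | diethyl (2S,4S)-2-[(R)-[(tert-butyldimethylsilyl)oxy]{4-[(triisopropylsilyl)oxy]phenyl}methyl]-4-[(R)-hydroxy{4-[(triisopropylsilyl)oxy]phenyl}methyl]pentanedioate | CCOC(=O)[C@H]([C@@H](O)c1ccc(O[Si](C(C)C)(C(C)C)C(C)C)cc1)C[C@@H]([C@@H](O[Si](C)(C)C(C)(C)C)c1ccc(O[Si](C(C)C)(C(C)C)C(C)C)cc1)C(=O)OCC | intermediate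
9 | (2R,4R)-2-[(R)-[(tert-butyldimethylsilyl)oxy]{4-[(triisopropylsilyl)oxy]phenyl}methyl]-4-[(R)-hydroxy{4-[(triisopropylsilyl)oxy]phenyl}methyl]pentane-1,5-diol | OC[C@H]([C@@H](O)c1ccc(O[Si](C(C)C)(C(C)C)C(C)C)cc1)C[C@@H]([C@@H](O[Si](C)(C)C(C)(C)C)c1ccc(O[Si](C(C)C)(C(C)C)C(C)C)cc1)CO | intermediate
10 | (2R,4R)-2-[(R)-[(tert-butyldimethylsilyl)oxy]{4-[(triisopropylsilyl)oxy]phenyl}methyl]-4-[(R)-hydroxy{4-[(triisopropylsilyl)oxy]phenyl}methyl]pentane-1,5-diyl bis(4-methylbenzenesulfonate) | Cc1ccc(cc1)S(=O)(=O)OC[C@H]([C@@H](O)c1ccc(O[Si](C(C)C)(C(C)C)C(C)C)cc1)C[C@@H]([C@@H](O[Si](C)(C)C(C)(C)C)c1ccc(O[Si](C(C)C)(C(C)C)C(C)C)cc1)COS(=O)(=O)c1ccc(C)cc1 | intermediate (not isolated)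
11 | [(2R,3R,5R)-5-[(R)-[(tert-butyldimethylsilyl)oxy]{4-[(triisopropylsilyl)oxy]phenyl}methyl]-2-{4-[(triisopropylsilyl)oxy]phenyl}oxan-3-yl]methyl 4-methylbenzenesulfonate | Cc1ccc(cc1)S(=O)(=O)OC[C@H]1C[C@@H]([C@@H](O[Si](C)(C)C(C)(C)C)c2ccc(O[Si](C(C)C)(C(C)C)C(C)C)cc2)CO[C@H]1c1ccc(O[Si](C(C)C)(C(C)C)C(C)C)cc1 | intermediate
12 | (2R,3S,5R)-5-[(R)-[(tert-butyldimethylsilyl)oxy]{4-[(triisopropylsilyl)oxy]phenyl}methyl]-3-(iodomethyl)-2-{4-[(triisopropylsilyl)oxy]phenyl}oxane | IC[C@H]1C[C@@H]([C@@H](O[Si](C)(C)C(C)(C)C)c2ccc(O[Si](C(C)C)(C(C)C)C(C)C)cc2)CO[C@H]1c1ccc(O[Si](C(C)C)(C(C)C)C(C)C)cc1 | intermediate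
13 | 4-[(tert-butyldimethylsilyl)oxy]benzaldehyde | CC(C)(C)[Si](C)(C)Oc1ccc(C=O)cc1 | starting material
14 | tert-butyl{4-[(E)-2-iodoethenyl]phenoxy}dimethylsilane | CC(C)(C)[Si](C)(C)Oc1ccc(/C=C/I)cc1 | intermediate
15 | {[(2R,3S,5R)-5-[(R)-[(tert-butyldimethylsilyl)oxy]{4-[(triisopropylsilyl)oxy]phenyl}methyl]-2-{4-[(triisopropylsilyl)oxy]phenyl}oxan-3-yl]methyl}zinc iodide | I[Zn]C[C@H]1C[C@@H]([C@@H](O[Si](C)(C)C(C)(C)C)c2ccc(O[Si](C(C)C)(C(C)C)C(C)C)cc2)CO[C@H]1c1ccc(O[Si](C(C)C)(C(C)C)C(C)C)cc1 | intermediate (not isolated)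
16 | (2R,3S,5R)-5-[(R)-[(tert-butyldimethylsilyl)oxy]{4-[(triisopropylsilyl)oxy]phenyl}methyl]-3-[(E)-3-{4-[(tert-butyldimethylsilyl)oxy]phenyl}prop-2-enyl]-2-{4-[(triisopropylsilyl)oxy]phenyl}oxane | CC(C)(C)[Si](C)(C)Oc1ccc(/C=C/C[C@H]2C[C@@H]([C@@H](O[Si](C)(C)C(C)(C)C)c3ccc(O[Si](C(C)C)(C(C)C)C(C)C)cc3)CO[C@H]2c2ccc(O[Si](C(C)C)(C(C)C)C(C)C)cc2)cc1 | intermediate
17 | 4-[(E)-3-[(2R,3S,5R)-5-[(R)-hydroxy(4-hydroxyphenyl)methyl]-2-(4-hydroxyphenyl)oxan-3-yl]prop-1-enyl]phenol | Oc1ccc(/C=C/C[C@H]2C[C@@H]([C@@H](O)c3ccc(O)cc3)CO[C@H]2c2ccc(O)cc2)cc1 | target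

## Step count and risk

Total step count: 11. Longest linear sequence: 10 (steps 1 to 8, 10, 11); step 9 is a one-step side branch.

**Step 3 (key step).**
- What may go wrong: no panel enzyme may turn over the bulky bis-substrate twice, so the reaction stalls at 5. The enzyme may select the syn α-epimer. α-Epimerisation may be too slow relative to reduction, which erodes the diastereoselectivity. Intermediate 5 may be sequestered as a cyclic hemiketal.
- Fallback (auxiliary-controlled two-directional anti-aldol): it sets out not from a numbered compound of the route but from commercial 4-hydroxybenzaldehyde, pentanedioyl dichloride and (R)-4-benzyl-1,3-oxazolidin-2-one, and it comes back to the route at compound 9.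
  - 4-Hydroxybenzaldehyde is silylated (TIPSCl, imidazole) to 4-[(triisopropylsilyl)oxy]benzaldehyde F1.
  - The lithiated auxiliary (n-BuLi, THF, −78 °C) is acylated with pentanedioyl dichloride to the bis-imide 1,5-bis[(4R)-4-benzyl-2-oxo-1,3-oxazolidin-3-yl]pentane-1,5-dione F2.
  - A magnesium-halide-catalysed anti-aldol reaction at both termini (MgCl2 cat., Et3N, TMSCl, EtOAc, rt) with F1 should give the anti,anti double adduct as its bis(trimethylsilyl ether) F3. The (R)-auxiliary is chosen on the premise that the chelated Z-enolate is attacked on the face away from the benzyl group.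
  - TFA in MeOH frees the diol F4.
  - Sub-stoichiometric TBSOTf with 2,6-lutidine gives the mono-TBS ether F5 (the two carbinols are homotopic).
  - LiBH4 removes both auxiliaries reductively and delivers 9.

**Step 5.**
- What may go wrong: the silylation is statistical. The two carbinols react independently, so one pass cannot exceed about half conversion to the mono-ether without building up the bis-ether, and material must be recycled.
- Fallback (intramolecular differentiation): it sets out from 7 and comes back at 9.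
  - Neutral transesterification (Bu2SnO cat., toluene, 90 °C, ethanol removed) should lactonise one carbinol onto the ester of the other half, giving the δ-lactone ethyl (2R,3S,5S)-5-[(R)-hydroxy(4-TIPSO-phenyl)methyl]-6-oxo-2-(4-TIPSO-phenyl)oxane-3-carboxylate F6. Only one hydroxyl is consumed, because a second lactone would need a strained bicyclic bis-lactone.
  - TBSOTf with 2,6-lutidine gives the silyl ether F7.
  - LiBH4 opens the lactone and reduces the ester to give 9.

**Step 7.**
- What may go wrong: sulfonylation of the secondary benzylic alcohol followed by ionisation at C2; Grob-type fragmentation or oxetane formation from the C2 alkoxide and the tosylate on the C3 arm; silyl migration under alkoxide conditions.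
- Fallback (redox cyclodehydration without sulfonates or strong base): it sets out from 9 and comes back at 12.
  - Mitsunobu cyclodehydration (PPh3, DIAD, THF, 0 °C) should activate a primary alcohol and let the C2 hydroxyl close the six-membered ring, giving [(2R,3R,5R)-5-[(R)-(TBSO)(4-TIPSO-phenyl)methyl]-2-(4-TIPSO-phenyl)oxan-3-yl]methanol F8.
  - Appel iodination (I2, PPh3, imidazole) then gives 12 directly.

**Step 10.**
- What may go wrong: sluggish zinc insertion at the β-branched iodide; β-hydride elimination or protodezincation of 15; homocoupling of 14.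
- Fallback (two-carbon extension then olefin metathesis): it sets out from 12 and 13 and comes back at 16.
  - Copper-catalysed coupling of 12 with vinylmagnesium bromide (CuI cat., THF, −30 °C) gives the allyl compound (2R,3S,5R)-5-[(R)-(TBSO)(4-TIPSO-phenyl)methyl]-3-(prop-2-enyl)-2-(4-TIPSO-phenyl)oxane F9.
  - Wittig methylenation of 13 (Ph3P=CH2) gives tert-butyl(4-ethenylphenoxy)dimethylsilane F10.
  - Cross-metathesis of F9 with excess F10, using second-generation Grubbs catalyst (H2IMes)(PCy3)Cl2Ru=CHPh in CH2Cl2 at 40 °C, should give the E alkene 16.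

## Further compounds

F1 | step 3 | 4-[(triisopropylsilyl)oxy]benzaldehyde | CC(C)[Si](Oc1ccc(C=O)cc1)(C(C)C)C(C)C
F2 | step 3 | 1,5-bis[(4R)-4-benzyl-2-oxo-1,3-oxazolidin-3-yl]pentane-1,5-dione | O=C1OC[C@@H](Cc2ccccc2)N1C(=O)CCCC(=O)N1[C@H](Cc2ccccc2)COC1=O
F3 | step 3 | bis(trimethylsilyl ether) of the (2S,4S)-2,4-bis[(R)-hydroxy(4-TIPSO-phenyl)methyl]pentanedioyl bis-imide | O=C1OC[C@@H](Cc2ccccc2)N1C(=O)[C@H]([C@@H](O[Si](C)(C)C)c1ccc(O[Si](C(C)C)(C(C)C)C(C)C)cc1)C[C@@H]([C@@H](O[Si](C)(C)C)c1ccc(O[Si](C(C)C)(C(C)C)C(C)C)cc1)C(=O)N1[C@H](Cc2ccccc2)COC1=O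
F4 | step 3 | (2S,4S)-2,4-bis[(R)-hydroxy(4-TIPSO-phenyl)methyl]-1,5-bis[(4R)-4-benzyl-2-oxo-1,3-oxazolidin-3-yl]pentane-1,5-dione | O=C1OC[C@@H](Cc2ccccc2)N1C(=O)[C@H]([C@@H](O)c1ccc(O[Si](C(C)C)(C(C)C)C(C)C)cc1)C[C@@H]([C@@H](O)c1ccc(O[Si](C(C)C)(C(C)C)C(C)C)cc1)C(=O)N1[C@H](Cc2ccccc2)COC1=O
F5 | step 3 | mono(tert-butyldimethylsilyl) ether of F4 | O=C1OC[C@@H](Cc2ccccc2)N1C(=O)[C@H]([C@@H](O)c1ccc(O[Si](C(C)C)(C(C)C)C(C)C)cc1)C[C@@H]([C@@H](O[Si](C)(C)C(C)(C)C)c1ccc(O[Si](C(C)C)(C(C)C)C(C)C)cc1)C(=O)N1[C@H](Cc2ccccc2)COC1=O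
F6 | step 5 | ethyl (2R,3S,5S)-5-[(R)-hydroxy(4-TIPSO-phenyl)methyl]-6-oxo-2-(4-TIPSO-phenyl)oxane-3-carboxylate | CCOC(=O)[C@H]1C[C@@H]([C@@H](O)c2ccc(O[Si](C(C)C)(C(C)C)C(C)C)cc2)C(=O)O[C@H]1c1ccc(O[Si](C(C)C)(C(C)C)C(C)C)cc1
F7 | step 5 | ethyl (2R,3S,5S)-5-[(R)-(TBSO)(4-TIPSO-phenyl)methyl]-6-oxo-2-(4-TIPSO-phenyl)oxane-3-carboxylate | CCOC(=O)[C@H]1C[C@@H]([C@@H](O[Si](C)(C)C(C)(C)C)c2ccc(O[Si](C(C)C)(C(C)C)C(C)C)cc2)C(=O)O[C@H]1c1ccc(O[Si](C(C)C)(C(C)C)C(C)C)cc1
F8 | step 7 | [(2R,3R,5R)-5-[(R)-(TBSO)(4-TIPSO-phenyl)methyl]-2-(4-TIPSO-phenyl)oxan-3-yl]methanol | OC[C@H]1C[C@@H]([C@@H](O[Si](C)(C)C(C)(C)C)c2ccc(O[Si](C(C)C)(C(C)C)C(C)C)cc2)CO[C@H]1c1ccc(O[Si](C(C)C)(C(C)C)C(C)C)cc1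
F9 | step 10 | (2R,3S,5R)-5-[(R)-(TBSO)(4-TIPSO-phenyl)methyl]-3-(prop-2-enyl)-2-(4-TIPSO-phenyl)oxane | C=CC[C@H]1C[C@@H]([C@@H](O[Si](C)(C)C(C)(C)C)c2ccc(O[Si](C(C)C)(C(C)C)C(C)C)cc2)CO[C@H]1c1ccc(O[Si](C(C)C)(C(C)C)C(C)C)cc1
F10 | step 10 | tert-butyl(4-ethenylphenoxy)dimethylsilane | C=Cc1ccc(O[Si](C)(C)C(C)(C)C)cc1
A1 | alternative 1 | (3S,5R)-5-[(R)-(TBSO)(4-TBSO-phenyl)methyl]-3-[(E)-3-(4-TBSO-phenyl)prop-2-enyl]oxan-2-one | CC(C)(C)[Si](C)(C)Oc1ccc(/C=C/C[C@H]2C[C@@H]([C@@H](O[Si](C)(C)C(C)(C)C)c3ccc(O[Si](C)(C)C(C)(C)C)cc3)COC2=O)cc1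
A2 | alternative 1 | (3S,5R)-5-[(R)-(TBSO)(4-TBSO-phenyl)methyl]-3-[(E)-3-(4-TBSO-phenyl)prop-2-enyl]-2-(4-TBSO-phenyl)oxan-2-ol (anomers) | CC(C)(C)[Si](C)(C)Oc1ccc(/C=C/C[C@H]2C[C@@H]([C@@H](O[Si](C)(C)C(C)(C)C)c3ccc(O[Si](C)(C)C(C)(C)C)cc3)COC2(O)c2ccc(O[Si](C)(C)C(C)(C)C)cc2)cc1
A3 | alternative 2 | acyclic quinone methide: 4-[(E)-5-(4-hydroxyphenyl)-2-{(2R,3R)-3-hydroxy-2-(hydroxymethyl)-3-(4-hydroxyphenyl)propyl}pent-4-enylidene]cyclohexa-2,5-dien-1-one, with C3, C5 and C1' as in the target | OC[C@H]([C@@H](O)c1ccc(O)cc1)C[C@H](C/C=C/c1ccc(O)cc1)C=C1C=CC(=O)C=C1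
A4 | alternative 3 | ethyl 2-[(S)-[(tert-butyldimethylsilyl)oxy]{4-[(tert-butyldimethylsilyl)oxy]phenyl}methyl]prop-2-enoate | CCOC(=O)C(=C)[C@@H](O[Si](C)(C)C(C)(C)C)c1ccc(O[Si](C)(C)C(C)(C)C)cc1
A5 | alternative 3 | (E)-1,5-bis{4-[(tert-butyldimethylsilyl)oxy]phenyl}pent-4-en-1-one | CC(C)(C)[Si](C)(C)Oc1ccc(/C=C/CCC(=O)c2ccc(O[Si](C)(C)C(C)(C)C)cc2)cc1
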